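**The bench.** As the chemist on these flasks, I wanted to know which way of adding E or L best keeps Z from going on to G.

| flask | E | L | remark | time |
|---|---|---|---|---|
| alder | 0.10 M | 0.090 M | run made earlier |  |
| oak | 0.10 M | 0.045 M | run made earlier |  |
| larch | 0.10 M | 0.18 M | run made earlier |  |
| south | 0.10 M (fed, over 15 min) | 0.0900 M | all else is in the flask from the start; the feed brings no volume worth counting | 40 min |
| north-east | 0.10 M (in portions, 3, over 15 min) | 0.0900 M | first portion at the start, last at 15 min | 40 min |
| south-east | 0.10 M | 0.0900 M | everything together at the start | 40 min |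
| west | 0.10 M | 0.0900 M (fed, over 15 min) | all else is in the flask from the start; the feed brings no volume worth counting | 40 min |

| run | time / min | Z / % | G / % |
|---|---|---|---|
| alder | 2.00 | 12.6 | 4.4 |
| alder | 3.00 | 14.6 | 7.1 |
| alder | 5.00 | 16.7 | 10.9 |
| alder | 8.00 | 17.5 | 13.4 |
| alder | 15.0 | 17.9 | 15.6 |
| alder | 25.0 | 17.4 | 17.1 |
| oak | 8.00 | 14.6 | 6.4 |
| oak | 15.0 | 15.1 | 7.3 |
| oak | 25.0 | 15.2 | 7.8 |
| oak | 30.0 | 15.5 | 7.3 |
| oak | 40.0 | 15.0 | 7.5 |
| oak | 50.0 | 15.0 | 7.7 |
| larch | 4.00 | 17.7 | 18.3 |
| larch | 6.00 | 17.7 | 23.0 |
| larch | 10.0 | 17.7 | 26.7 |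
| larch | 20.0 | 16.6 | 29.2 |
| larch | 30.0 | 17.5 | 29.8 |
| larch | 50.0 | 17.3 | 29.9 |

(each reading ± 0.3 percentage points)

- amounts and yields of D count J too
- given per volume of solution although it is solid: J
- the numbers in the tables scatter by 0.3 percentage points (one standard deviation)
- what may be going on: 2 L -> Q; E + L -> Z + D; E + L -> X + D; L + X -> G + D; J <-> D; L + Z -> G + D

- the flask with the highest share of Z in Z plus G ("all alike" if they lie within 1.5 percentage points) (south / north-east / south-east / west / all alike)
- share of Z in Z plus G at the end, south
- share of Z in Z plus G at the end, north-east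
- share of Z in Z plus G at the end, south-east
- share of Z in Z plus G at the end, west

**Fastest rung.** Z and E compete for the same L, so dividing their two rates removes both L and the clock. Z therefore stops gaining when the E left stands at a fixed multiple of Z. I worked with the fraction left: E left is the charge minus Z and G, with X counted as nil. Larch made the most G, and its Z was flat from 4.00 min. Its last reading gave κ = 3.05, the ratio of E left to Z on the flat top. This is a selectivity factor: at equal concentrations, Z takes L faster than E does.

**Next rung.** L also destroys itself. Counting one L in Z and two in G, oak's last reading left 32.4% of its L unaccounted for, and larch's left 57.2%. I put most of that share down to Q, and it was larger at the higher L charge.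

**Slowest rung.** Readings stood still by 15.0 min in oak and by 30.0 min in larch, so I took 40 min as the end. I expected south-east to repeat alder, whose last share was 50.4%. In south, L meets little E early and loses more to Q, so I expected E to stay far above κ times Z and the share to be the highest. In west, thin L loses less, so I expected E to fall to about κ times Z.

**The outcome.** The forecast gave 55% for south, 48.5% for north-east, 49.5% for south-east and 46% for west, holding that “The share depends on how far E is converted”. The flasks gave 61.1%, 49.9%, 51.7% and 42.6% in that order, with south highest.

    2 L → Q (k = 0.0300 L mol⁻¹ s⁻¹)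
    E + L → Z + D (k = 0.0270 L mol⁻¹ s⁻¹)
    E + L → X + D (k = 0.00250 L mol⁻¹ s⁻¹)
    L + X → G + D (k = 0.00960 L mol⁻¹ s⁻¹)
    J ⇌ D, rate k5*(cs5 - [D]) while solid is left; crystals form when [D] > cs5 (solubility = 0.0610 M, k = 0.590 s⁻¹)
    L + Z → G + D (k = 0.0860 L mol⁻¹ s⁻¹)

**The check.** West ended with E over Z at 3.04, beside the κ read from larch. The neighbour of west charged with 0.22 M of L ended at 2.27, below κ, with Z at 11.7%. The gap of 18 percentage points between south and west comes from 2 L → Q and L + Z → G acting together, each being a part of the cause. Without L + Z → G that gap is 0.66 points, and without 2 L → Q it is −3.9 points.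

The readings come from a simulation with constants of no real substance.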